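The route rests on opening ring B of the second coumarin. Its benzene ring (B4a, B5, B6, B7, B8, B8a) carries the lactone oxygen on B8a, the alkenyl arm on B8 and the methoxy group on B7, the contiguous pattern that a vinylketene–alkoxyalkyne benzannulation delivers. In one thermal operation cyclobutenone and a methyl ynol ether give ring B as a free B8a phenol with the B7 methyl ether already in place. The precursor is the E-enynyl methyl ether 23, which already carries coumarin A and both stereocentres, set from (R)-linalool by a lactone Ireland–Claisen rearrangement. Ortho-formylation and an ylide annulation then close coumarin B.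

Key step: step 16

Labels: cyclohexene carbons run from C1 (CH bearing coumarin A) to C6 (quaternary carbon); coumarin atoms carry the prefix A or B.
Assumption: (R)-linalool of high enantiomeric purity is used; its carbinol centre is the only source of absolute configuration.
Remarks on the design:
- The sigmatropic step uses a six-membered lactone and gives a carbocycle of the same ring size.
- The C6 acid is taken to the aldehyde through its chloride, because a hydride reagent strong enough to reduce a carboxylic acid would also open the lactone of coumarin A.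
- The alkynyl ether is kept as the methyl ether: it has no β-hydrogen for retro-ene loss on heating and delivers the B7 methoxy group directly.

Step 1
Reactants: 1 4-bromobenzene-1,3-diol (4-bromoresorcinol)
Product: 2 6-bromo-7-hydroxy-2H-chromen-2-one
Conditions: DL-malic acid, conc. H2SO4, 110 °C
Reagents that add atoms: malic acid, OC(CC(O)=O)C(O)=O
Why: von Pechmann condensation, in which malic acid loses CO and water to formylacetic acid and the ring closes at the carbon para to one hydroxyl and ortho to the other, so bromine ends on C6 and the free hydroxyl on C7.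

Step 2
Reactants: 2 6-bromo-7-hydroxy-2H-chromen-2-one
Product: 3 6-bromo-7-methoxy-2H-chromen-2-one
Conditions: MeI, K2CO3, acetone, reflux
Reagents that add atoms: iodomethane, CI
Why: Williamson ether synthesis on an acidic phenol under conditions that leave the coumarin lactone closed.

Step 3
Reactants: 3 6-bromo-7-methoxy-2H-chromen-2-one
Product: 4 6-ethenyl-7-methoxy-2H-chromen-2-one
Conditions: potassium vinyltrifluoroborate, PdCl2(dppf) (3 mol%), Et3N, n-PrOH, 95 °C
Reagents that add atoms: potassium vinyltrifluoroborate, C=C[B-](F)(F)F.[K+]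
Why: Suzuki–Miyaura vinylation of an aryl bromide with an amine base, which avoids hydroxide opening of the lactone.

Step 4
Reactants: 5 (R)-linalool, (3R)-3,7-dimethylocta-1,6-dien-3-ol
Product: 6 (5R)-5-ethenyl-5-methyloxolan-2-ol (both anomers)
Conditions: O3 (1.0 equiv, Sudan Red 7B as end-point indicator), CH2Cl2/MeOH, −78 °C; then Me2S, −78 °C to rt
Reagents that add atoms: ozone, [O-][O+]=O
Why: ozonolysis with reductive work-up, in which the electron-rich trisubstituted alkene reacts well before the vinyl group next to the carbinol and the hydroxy aldehyde closes to the lactol with the carbinol centre untouched.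

Step 5
Reactants: 6 (5R)-5-ethenyl-5-methyloxolan-2-ol
Product: 7 (3R)-7-methoxy-3-methylhepta-1,6-dien-3-ol (E/Z mixture at the enol ether)
Conditions: MeOCH2PPh3Cl (3 equiv), KOtBu (3 equiv), THF, 0 °C; then 6, 0 °C to rt
Reagents that add atoms: (methoxymethyl)triphenylphosphonium chloride, COC[P+](c1ccccc1)(c1ccccc1)c1ccccc1.[Cl-]
Why: Wittig olefination of a lactol through its open hydroxy-aldehyde form, adding the one carbon that turns the five-membered lactol into a six-membered one.

Step 6
Reactants: 7 (3R)-7-methoxy-3-methylhepta-1,6-dien-3-ol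
Product: 9 (6R)-6-ethenyl-6-methyloxan-2-one, via lactol (6R)-6-ethenyl-6-methyloxan-2-ol 8 (not isolated)
Conditions: 0.5 M HCl, MeCN/H2O, rt; then NaHCO3, TEMPO (10 mol%), PhI(OAc)2 (1.5 equiv), rt
Reagents that add atoms: water, O
Why: enol ether hydrolysis gives the six-membered lactol, and the oxoammonium (TEMPO/PhI(OAc)2) oxidation takes it to the lactone without the chromium reagents that would transpose a tertiary allylic alcohol.

Step 7
Reactants: 9 (6R)-6-ethenyl-6-methyloxan-2-one
Product: 10 (6R)-6-ethenyl-3,6-dimethyloxan-2-one (both C3 epimers)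
Conditions: LiN(iPr)2, THF, −78 °C; MeI, −78 to −40 °C
Reagents that add atoms: iodomethane, CI
Why: lactone enolate alkylation kept cold so that the enolate does not rearrange; the C3 configuration is irrelevant because C3 becomes trigonal in step 9.

Step 8
Reactants: 10 (6R)-6-ethenyl-3,6-dimethyloxan-2-one; 4 6-ethenyl-7-methoxy-2H-chromen-2-one
Product: 11 (6R)-6-[(E)-2-(7-methoxy-2-oxo-2H-chromen-6-yl)ethenyl]-3,6-dimethyloxan-2-one (both C3 epimers)
Conditions: 4 (2.5 equiv), second-generation Hoveyda–Grubbs catalyst RuCl2(H2IMes)(=CH-C6H4-2-OiPr) (5–10 mol%), CH2Cl2, 40 °C, argon sweep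
Reagents that add atoms: none
Why: olefin cross-metathesis between a styrene that dimerizes reversibly and a vinyl group on a fully substituted carbon that cannot homodimerize favours the cross product as the E-alkene, and the ruthenium carbene, unlike zerovalent palladium, cannot ionize the tertiary allylic C–O bond, so the carbinol configuration is kept.

Step 9
Reactants: 11 (6R)-6-[(E)-2-(7-methoxy-2-oxo-2H-chromen-6-yl)ethenyl]-3,6-dimethyloxan-2-one
Product: 14 (1S,2S)-2-(7-methoxy-2-oxo-2H-chromen-6-yl)-1,4-dimethylcyclohex-3-ene-1-carboxylic acid (aryl cis to carboxyl), via silyl ketene acetal 12 (not isolated), via trimethylsilyl ester 13 (not isolated)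
Conditions: LiN(SiMe3)2, Me3SiCl/Et3N (premixed), THF, −78 °C to rt; toluene, 105 °C; then 1 M HCl, rt
Reagents that add atoms: none
Why: Ireland–Claisen rearrangement of a lactone silyl ketene acetal, in which the two-carbon tether forces a boat transition state, so the ring-fixed ketene acetal geometry, the E-styryl geometry and the R carbinol centre together fix C1 and C6 with aryl cis to carboxyl and in the absolute sense of the target while the carbinol centre becomes the ring alkene.

Step 10
Reactants: 14 (1S,2S)-2-(7-methoxy-2-oxo-2H-chromen-6-yl)-1,4-dimethylcyclohex-3-ene-1-carboxylic acid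
Product: 16 (1S,2S)-2-(7-methoxy-2-oxo-2H-chromen-6-yl)-1,4-dimethylcyclohex-3-ene-1-carbaldehyde, via acid chloride 15 (not isolated)
Conditions: 1-chloro-N,N,2-trimethylprop-1-en-1-amine, CH2Cl2, 0 °C to rt; then LiAlH(OtBu)3, THF, −78 °C
Reagents that add atoms: none
Why: the Ghosez chloroenamine makes the hindered acid chloride without free HCl, and partial reduction with the bulky alkoxyaluminium hydride stops at the aldehyde and spares the coumarin lactone, while the quaternary centre cannot epimerize.

Step 11
Reactants: 16 (1S,2S)-2-(7-methoxy-2-oxo-2H-chromen-6-yl)-1,4-dimethylcyclohex-3-ene-1-carbaldehyde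
Product: 17 6-[(1R,6S)-6-[(E)-2-iodoethenyl]-3,6-dimethylcyclohex-2-en-1-yl]-7-methoxy-2H-chromen-2-one
Conditions: CrCl2 (6 equiv), CHI3 (2 equiv), THF, 0 °C to rt
Reagents that add atoms: iodoform, IC(I)I
Why: Takai iodo-olefination, which is E-selective and most so for a hindered non-enolizable aldehyde, under conditions that do not touch the lactone.

Step 12
Reactants: 18 2-chloro-1,1-dimethoxyethane
Product: 20 methoxyethyne, via sodium methoxyacetylide 19 (not isolated)
Conditions: NaNH2 (3.2 equiv), liq. NH3, −33 °C; NH3 evaporated; cold brine, −20 °C; distilled into a −78 °C trap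
Reagents that add atoms: none
Why: two base-induced eliminations (HCl, then methanol) and deprotonation give the sodium acetylide, which the aqueous quench protonates to the volatile alkynyl ether.

Step 13
Reactants: 17 6-[(1R,6S)-6-[(E)-2-iodoethenyl]-3,6-dimethylcyclohex-2-en-1-yl]-7-methoxy-2H-chromen-2-one; 20 methoxyethyne
Product: 23 7-methoxy-6-[(1R,6R)-6-[(E)-4-methoxybut-1-en-3-yn-1-yl]-3,6-dimethylcyclohex-2-en-1-yl]-2H-chromen-2-one, via lithium methoxyacetylide 21 (not isolated), via chloro(methoxyethynyl)zinc 22 (not isolated)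
Conditions: 20 (2 equiv), n-BuLi, THF, −78 °C; ZnCl2, −78 to 0 °C; then 17, Pd(PPh3)4 (5 mol%), THF, rt
Reagents that add atoms: none
Why: Negishi coupling of an alkenyl iodide with an alkoxyethynylzinc halide proceeds with retention of the E geometry, and the zinc acetylide is too weak a nucleophile to attack the lactone.

Step 14
Reactants: 24 3-oxocyclobutane-1-carboxylic acid
Product: 25 3-bromocyclobutan-1-one
Conditions: HgO, Br2, MgSO4, CH2Cl2, reflux
Reagents that add atoms: bromine, BrBr
Why: Cristol–Firth variant of the Hunsdiecker bromodecarboxylation, a radical chain through the acyl hypobromite.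

Step 15
Reactants: 25 3-bromocyclobutan-1-one
Product: 26 cyclobut-2-en-1-one
Conditions: n-Bu3N, rt, product distilled at reduced pressure into a −78 °C trap
Reagents that add atoms: none
Why: E1cB-type dehydrobromination of a β-bromo ketone by a hindered amine, with the sensitive enone removed as it forms.

Step 16
Reactants: 23 7-methoxy-6-[(1R,6R)-6-[(E)-4-methoxybut-1-en-3-yn-1-yl]-3,6-dimethylcyclohex-2-en-1-yl]-2H-chromen-2-one; 26 cyclobut-2-en-1-one
Product: 31 6-[(1R,6R)-6-[(E)-2-(2-hydroxy-6-methoxyphenyl)ethenyl]-3,6-dimethylcyclohex-2-en-1-yl]-7-methoxy-2H-chromen-2-one, via vinylketene 27 (not isolated), via 4-vinylcyclobutenone adduct 28 (not isolated), via dienylketene 29 (not isolated), via cyclohexadienone 30 (not isolated)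
Conditions: 26 (2.5 equiv, in portions), toluene, sealed tube, 80 °C then 110 °C; then K2CO3, MeOH, rt (cleaves any O-acylated product); dilute HCl work-up
Reagents that add atoms: none
Why: On heating, 26 opens by 4π-electrocyclic ring opening to vinylketene 27, whose ketene C=C adds [2+2] to the ynol ether triple bond of 23; the 4-vinylcyclobutenone 28 reopens to dienylketene 29, which undergoes thermal disrotatory 6π-electrocyclization to 30 and enolizes to the phenol. This is the Danheiser benzannulation of a cyclobutenone with an alkoxyalkyne, a known reaction type. The only lasting ring is benzene ring B, closed by the 6π-electrocyclization (B4a–B8a) after the [2+2] step has made B8–B8a and B6–B7; the transient four-membered ring is closed by the [2+2] cycloaddition and opened again. No stereocentre is created, since the sp3 carbon of 28 is lost on ring opening, and the neutral thermal conditions leave C1, C6, the E-alkene and coumarin A untouched. The step needs regio- and chemoselectivity: the oxygen lone pair makes the alkyne carbon bearing the alkenyl arm the nucleophilic terminus, so it bonds to the ketene carbonyl carbon and the arm ends between OH and OMe, and the ynol ether is far more ketenophilic than the ring alkene, the arm alkene or the coumarin enoate.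

Step 17
Reactants: 31 6-[(1R,6R)-6-[(E)-2-(2-hydroxy-6-methoxyphenyl)ethenyl]-3,6-dimethylcyclohex-2-en-1-yl]-7-methoxy-2H-chromen-2-one
Product: 32 2-hydroxy-4-methoxy-3-[(E)-2-[(1R,2R)-2-(7-methoxy-2-oxo-2H-chromen-6-yl)-1,4-dimethylcyclohex-3-en-1-yl]ethenyl]benzaldehyde
Conditions: MgCl2, Et3N, (CH2O)n, MeCN, 80 °C
Reagents that add atoms: formaldehyde (as paraformaldehyde), C=O
Why: Casnati–Skattebøl ortho-formylation, in which the magnesium phenoxide delivers formaldehyde only to the free ortho carbon B4a (also para to the B7 methoxy group) and a second formaldehyde oxidizes the benzylic alkoxide by hydride transfer.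

Step 18
Reactants: 32 2-hydroxy-4-methoxy-3-[(E)-2-[(1R,2R)-2-(7-methoxy-2-oxo-2H-chromen-6-yl)-1,4-dimethylcyclohex-3-en-1-yl]ethenyl]benzaldehyde
Product: 34 7-methoxy-6-[(1R,6R)-6-[(E)-2-(7-methoxy-2-oxo-2H-chromen-8-yl)ethenyl]-3,6-dimethylcyclohex-2-en-1-yl]-2H-chromen-2-one, via acyl ylide 33 (not isolated)
Conditions: Ph3P=C=C=O (1.5 equiv), toluene, 110 °C
Reagents that add atoms: (triphenylphosphoranylidene)ketene (Bestmann ylide), O=C=C=P(c1ccccc1)(c1ccccc1)c1ccccc1
Why: the phenol adds across the cumulated ylide to give an aryl ester ylide, and the intramolecular Wittig reaction with the ortho aldehyde closes the pyranone with the cis alkene that the ring demands, well below the temperature needed to isomerize an open E-cinnamate.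

Compound list
1 | 4-bromobenzene-1,3-diol (4-bromoresorcinol) | Oc1ccc(Br)c(O)c1 | starting material
2 | 6-bromo-7-hydroxy-2H-chromen-2-one | Oc1cc2oc(=O)ccc2cc1Br | intermediate
3 | 6-bromo-7-methoxy-2H-chromen-2-one | COc1cc2oc(=O)ccc2cc1Br | intermediate
4 | 6-ethenyl-7-methoxy-2H-chromen-2-one | COc1cc2oc(=O)ccc2cc1C=C | intermediate
5 | (R)-linalool, (3R)-3,7-dimethylocta-1,6-dien-3-ol | C=C[C@](C)(O)CCC=C(C)C | starting material
6 | (5R)-5-ethenyl-5-methyloxolan-2-ol (both anomers) | OC1CC[C@](C)(C=C)O1 | intermediate
7 | (3R)-7-methoxy-3-methylhepta-1,6-dien-3-ol (E/Z mixture) | COC=CCC[C@@](C)(O)C=C | intermediate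
8 | (6R)-6-ethenyl-6-methyloxan-2-ol | OC1CCC[C@](C)(C=C)O1 | intermediate (not isolated)
9 | (6R)-6-ethenyl-6-methyloxan-2-one | O=C1CCC[C@](C)(C=C)O1 | intermediate
10 | (6R)-6-ethenyl-3,6-dimethyloxan-2-one (both C3 epimers) | CC1CC[C@](C)(C=C)OC1=O | intermediate
11 | (6R)-6-[(E)-2-(7-methoxy-2-oxo-2H-chromen-6-yl)ethenyl]-3,6-dimethyloxan-2-one (both C3 epimers) | CC1CC[C@](C)(/C=C/c2cc3ccc(=O)oc3cc2OC)OC1=O | intermediate
12 | 6-[(E)-2-[(2R)-2,5-dimethyl-6-(trimethylsilyloxy)-3,4-dihydro-2H-pyran-2-yl]ethenyl]-7-methoxy-2H-chromen-2-one (silyl ketene acetal) | CC1=C(O[Si](C)(C)C)O[C@@](C)(/C=C/c2cc3ccc(=O)oc3cc2OC)CC1 | intermediate (not isolated)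
13 | trimethylsilyl (1S,2S)-2-(7-methoxy-2-oxo-2H-chromen-6-yl)-1,4-dimethylcyclohex-3-ene-1-carboxylate | COc1cc2oc(=O)ccc2cc1[C@@H]1C=C(C)CC[C@]1(C)C(=O)O[Si](C)(C)C | intermediate (not isolated)
14 | (1S,2S)-2-(7-methoxy-2-oxo-2H-chromen-6-yl)-1,4-dimethylcyclohex-3-ene-1-carboxylic acid | COc1cc2oc(=O)ccc2cc1[C@@H]1C=C(C)CC[C@]1(C)C(=O)O | intermediate
15 | (1S,2S)-2-(7-methoxy-2-oxo-2H-chromen-6-yl)-1,4-dimethylcyclohex-3-ene-1-carbonyl chloride | COc1cc2oc(=O)ccc2cc1[C@@H]1C=C(C)CC[C@]1(C)C(Cl)=O | intermediate (not isolated)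
16 | (1S,2S)-2-(7-methoxy-2-oxo-2H-chromen-6-yl)-1,4-dimethylcyclohex-3-ene-1-carbaldehyde | COc1cc2oc(=O)ccc2cc1[C@@H]1C=C(C)CC[C@]1(C)C=O | intermediate
17 | 6-[(1R,6S)-6-[(E)-2-iodoethenyl]-3,6-dimethylcyclohex-2-en-1-yl]-7-methoxy-2H-chromen-2-one | COc1cc2oc(=O)ccc2cc1[C@@H]1C=C(C)CC[C@]1(C)/C=C/I | intermediate
18 | 2-chloro-1,1-dimethoxyethane | COC(CCl)OC | starting material
19 | sodium methoxyacetylide | [Na+].[C-]#COC | intermediate (not isolated)
20 | methoxyethyne | COC#C | intermediate
21 | lithium methoxyacetylide | [Li]C#COC | intermediate (not isolated)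
22 | chloro(methoxyethynyl)zinc | COC#C[Zn]Cl | intermediate (not isolated)
23 | 7-methoxy-6-[(1R,6R)-6-[(E)-4-methoxybut-1-en-3-yn-1-yl]-3,6-dimethylcyclohex-2-en-1-yl]-2H-chromen-2-one | COc1cc2oc(=O)ccc2cc1[C@@H]1C=C(C)CC[C@]1(C)/C=C/C#COC | intermediate
24 | 3-oxocyclobutane-1-carboxylic acid | O=C1CC(C(=O)O)C1 | starting material
25 | 3-bromocyclobutan-1-one | O=C1CC(Br)C1 | intermediate
26 | cyclobut-2-en-1-one | O=C1C=CC1 | intermediate
27 | buta-1,3-dien-1-one (vinylketene) | C=CC=C=O | intermediate (not isolated)
28 | 4-ethenyl-3-methoxy-2-[(E)-2-[(1R,2R)-2-(7-methoxy-2-oxo-2H-chromen-6-yl)-1,4-dimethylcyclohex-3-en-1-yl]ethenyl]cyclobut-2-en-1-one (both C4 epimers) | COc1cc2oc(=O)ccc2cc1[C@@H]1C=C(C)CC[C@]1(C)/C=C/C1=C(OC)C(C=C)C1=O | intermediate (not isolated)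
29 | 3-methoxy-2-[(E)-2-[(1R,2R)-2-(7-methoxy-2-oxo-2H-chromen-6-yl)-1,4-dimethylcyclohex-3-en-1-yl]ethenyl]hexa-1,3,5-trien-1-one (ketene carbon and terminal vinyl cis across the central double bond) | COc1cc2oc(=O)ccc2cc1[C@@H]1C=C(C)CC[C@]1(C)/C=C/C(=C=O)/C(OC)=C\C=C | intermediate (not isolated)
30 | 3-methoxy-2-[(E)-2-[(1R,2R)-2-(7-methoxy-2-oxo-2H-chromen-6-yl)-1,4-dimethylcyclohex-3-en-1-yl]ethenyl]cyclohexa-2,4-dien-1-one | COc1cc2oc(=O)ccc2cc1[C@@H]1C=C(C)CC[C@]1(C)/C=C/C1=C(OC)C=CCC1=O | intermediate (not isolated)
31 | 6-[(1R,6R)-6-[(E)-2-(2-hydroxy-6-methoxyphenyl)ethenyl]-3,6-dimethylcyclohex-2-en-1-yl]-7-methoxy-2H-chromen-2-one | COc1cc2oc(=O)ccc2cc1[C@@H]1C=C(C)CC[C@]1(C)/C=C/c1c(O)cccc1OC | intermediate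
32 | 2-hydroxy-4-methoxy-3-[(E)-2-[(1R,2R)-2-(7-methoxy-2-oxo-2H-chromen-6-yl)-1,4-dimethylcyclohex-3-en-1-yl]ethenyl]benzaldehyde | COc1cc2oc(=O)ccc2cc1[C@@H]1C=C(C)CC[C@]1(C)/C=C/c1c(OC)ccc(C=O)c1O | intermediate
33 | aryl (triphenylphosphoranylidene)acetate formed at the phenol oxygen of 32 | COc1cc2oc(=O)ccc2cc1[C@@H]1C=C(C)CC[C@]1(C)/C=C/c1c(OC)ccc(C=O)c1OC(=O)C=P(c1ccccc1)(c1ccccc1)c1ccccc1 | intermediate (not isolated)
34 | 7-methoxy-6-[(1R,6R)-6-[(E)-2-(7-methoxy-2-oxo-2H-chromen-8-yl)ethenyl]-3,6-dimethylcyclohex-2-en-1-yl]-2H-chromen-2-one (CNP0287121.3) | COc1cc2oc(=O)ccc2cc1[C@@H]1C=C(C)CC[C@]1(C)/C=C/c1c(OC)ccc2ccc(=O)oc12 | target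

Total step count: 18.
Longest linear sequence: 12 steps (5 to 34 through steps 4–11, 13, 16, 17 and 18).

Steps most likely to fail

Step 16. The parent vinylketene may be consumed by self-condensation and by acylating the product phenol faster than the hindered alkynyl ether intercepts it, so conversion of 23 could stall. The fallback sets out from vinyl iodide 17 and returns at phenol 31 with ring B brought in preformed. 3-Methoxyphenol is protected (MOMCl, iPr2NEt, CH2Cl2) as 1-methoxy-3-(methoxymethoxy)benzene F1. This is lithiated between its two oxygen substituents (n-BuLi, THF, 0 °C) and quenched with B(OiPr)3 to give [2-methoxy-6-(methoxymethoxy)phenyl]boronic acid F2. Suzuki–Miyaura coupling of F2 with 17 (Pd(OAc)2, SPhos, K3PO4, THF/H2O, 40 °C) should give, with retention of the E geometry, the methoxymethyl ether of 31 F3. HCl in MeOH at rt then removes the acetal and rejoins the route at 31.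

Step 9. The boat transition state that joins a quaternary and a benzylic carbon is congested, so the silyl ketene acetal may lose the tertiary allylic carboxylate by ionization and elimination instead of rearranging, or the lactone enolate may add to the coumarin before it is silylated. The fallback sets out from bromide 3 and returns at aldehyde 16 by building the cyclohexene through a cycloaddition. Heck coupling of 3 with 2-methylbut-3-en-2-ol (Pd(OAc)2, P(o-tol)3, Et3N, MeCN, 90 °C) gives the tertiary allylic alcohol 6-[(E)-3-hydroxy-3-methylbut-1-en-1-yl]-7-methoxy-2H-chromen-2-one F4. Dehydration (MsCl, Et3N, then DBU) gives the diene 7-methoxy-6-[(E)-3-methylbuta-1,3-dien-1-yl]-2H-chromen-2-one F5. An enantioselective Diels–Alder reaction of F5 with methacrolein follows, catalysed by the triflimide salt of the diphenylprolinol-derived B-(o-tolyl)oxazaborolidine (CH2Cl2, −78 to −40 °C), with the catalyst enantiomer matched to the (1S,2S) product in a test run. The aryl and methyl groups of the diene both direct the formyl-bearing carbon next to C1, and the endo approach of the formyl group places it cis to the aryl group, giving 16.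

Step 8. The fully substituted allylic carbon slows productive metathesis, so the vinylcoumarin may homodimerize to the stilbene while the catalyst decays before the lactone is consumed. The fallback sets out from bromide 3 and lactone 10 and returns at 11 by forming the aryl–alkene bond instead of the alkene. Heck arylation of 10 with 3 is run phosphine-free (Pd(OAc)2, Bu4NCl, NaHCO3, DMF, 90 °C), so that the aryl bromide intercepts zerovalent palladium before it can ionize the allylic lactone. β-Hydride elimination toward the benzylic carbon then gives the E-styryl lactone 11.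

Further compounds
F1 | step 16 | 1-methoxy-3-(methoxymethoxy)benzene | COCOc1cccc(OC)c1
F2 | step 16 | [2-methoxy-6-(methoxymethoxy)phenyl]boronic acid | COCOc1cccc(OC)c1B(O)O
F3 | step 16 | 7-methoxy-6-[(1R,6R)-6-[(E)-2-[2-methoxy-6-(methoxymethoxy)phenyl]ethenyl]-3,6-dimethylcyclohex-2-en-1-yl]-2H-chromen-2-one | COc1cc2oc(=O)ccc2cc1[C@@H]1C=C(C)CC[C@]1(C)/C=C/c1c(OCOC)cccc1OC
F4 | step 9 | 6-[(E)-3-hydroxy-3-methylbut-1-en-1-yl]-7-methoxy-2H-chromen-2-one | COc1cc2oc(=O)ccc2cc1/C=C/C(C)(C)O
F5 | step 9 | 7-methoxy-6-[(E)-3-methylbuta-1,3-dien-1-yl]-2H-chromen-2-one | COc1cc2oc(=O)ccc2cc1/C=C/C(C)=C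
F0 | step 8 | none | none
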